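**Plan**

1. Numbering (chromene): O1, C2, C3, C4, C4a, C5, C6, C7, C8, C8a; ring A is the carbocycle C4a–C8a, ring B the pyranone.
2. Retrosynthesis: close the acid onto the C7 enol as a temporary enol δ-lactone (ring C) and cut C8–CH(Ph); then cut C5–C4a and C8a–C8 of ring A in one operation; then cut C6–prenyl, C6–CH2, and O1–C8a/C4–C4a of ring B.
3. Enabling feature: ring A is a cyclic β-triketone whose C5–C6–C7–C8 unit is an open α,α-dialkyl acetoacetate (C5 ester electrophile, C8 methyl-ketone nucleophile, quaternary C6 between them). The C4a=C8a bond is the α,β-bond of ring B with C8a at the carboxyl oxidation level (a 6-ethoxy-2,3-dihydropyran-4-one), so one addition–elimination/Dieckmann cascade makes both bonds.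
4. Forward order: ring B (24) from an aldol-derived ynone; quaternary β-keto ester 15; ring A by annulation of 15 onto 24; ring C closed in step 13 and opened in step 14.
5. Stereochemistry: C2/C3 from an Evans syn aldol; the side-chain centre from a copper-catalysed SN2′ allylic alkylation; C6 from a valine-enamine alkylation before the key step; the benzylic centre from a chiral triazolium catalyst.

Key step: step 12

Assumption: ring A is written as the C4-enol tautomer of the given SMILES (all tautomers are one compound); for each chiral catalyst or auxiliary the antipode expected from its accepted model to give the drawn product is intended, and the other antipode would be used if the sense proved opposite.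

**Route**

Step 1
Reactants: 1 (E)-1,4-dibromobut-2-ene; 2 2-(2-bromoethyl)-2-methyl-1,3-dioxolane
Product: 4 2-[(3R)-3-(bromomethyl)pent-4-en-1-yl]-2-methyl-1,3-dioxolane, via Grignard reagent 3 (not isolated)
Conditions: 2, Mg, Et2O, 25 °C; then 1, Cu(O2C-2-C4H3S) (monovalent copper thiophene-2-carboxylate, 3 mol %), (R)-BINOL phosphoramidite of bis[(R)-1-(2-methoxyphenyl)ethyl]amine (3.3 mol %), CH2Cl2, −78 °C
Reagents that add atoms: none
Why: Copper-catalysed asymmetric allylic alkylation (SN2′): the chiral phosphoramidite–copper complex should deliver the Grignard carbon to one enantiotopic face of the γ-carbon of the symmetrical dibromide and set the 3R centre, while the second bromide ends as a primary CH2Br that is inert here and serves later as the alkylating handle.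

Step 2
Reactants: 4
Product: 5 2-[(3R)-3-(bromomethyl)-5-methylhex-4-en-1-yl]-2-methyl-1,3-dioxolane
Conditions: 2-methyl-2-butene (excess), RuCl2(=CHPh)(H2IMes)(PCy3) (second-generation Grubbs catalyst, 3 mol %), CH2Cl2, 40 °C
Reagents that add atoms: 2-methyl-2-butene, CC=C(C)C
Why: Olefin cross-metathesis of the monosubstituted alkene with excess 2-methyl-2-butene should give the trisubstituted isobutenyl group, and because the future 1,1-disubstituted alkene is still masked as the ketal no ring-closing metathesis can compete.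

Step 3
Reactants: 5
Product: 6 (5R)-5-(bromomethyl)-7-methyloct-6-en-2-one
Conditions: 1 M HCl, THF, 23 °C
Reagents that add atoms: water, O
Why: Acid-catalysed acetal hydrolysis should unmask the methyl ketone without touching the bromide, the alkene or the stereocentre, which is not α to the carbonyl.

Step 4
Reactants: 6
Product: 7 (5R)-5-(bromomethyl)-2,7-dimethylocta-1,6-diene
Conditions: Ph3PCH3Br, KOt-Bu, THF, −78 → 0 °C
Reagents that add atoms: methyltriphenylphosphonium bromide, C[P+](c1ccccc1)(c1ccccc1)c1ccccc1.[Br-]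
Why: Wittig methylenation of the methyl ketone is expected to be faster at low temperature than enolisation or alkylation of the ylide by the β-branched primary bromide.

Step 5
Reactants: 7; 8 methyl 3-oxobutanoate (methyl acetoacetate)
Product: 9 methyl (4S)-2-acetyl-7-methyl-4-(2-methylprop-1-en-1-yl)oct-7-enoate (both C2 epimers)
Conditions: K2CO3, NaI (20 mol %), DMF, 60 °C
Reagents that add atoms: none
Why: Acetoacetic ester alkylation (SN2, with the iodide formed in situ by Finkelstein exchange) joins the future C6 to the side chain, and the new C2 centre is left uncontrolled because it becomes sp2 in step 6.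

Step 6
Reactants: 9; 10 L-valine tert-butyl ester hydrochloride
Product: 11 methyl (2Z,4S)-2-[1-{[(2S)-1-(tert-butoxy)-3-methyl-1-oxobutan-2-yl]amino}ethylidene]-7-methyl-4-(2-methylprop-1-en-1-yl)oct-7-enoate
Conditions: Et3N (1.0 equiv), BF3·OEt2 (5 mol %), toluene, reflux, Dean–Stark
Reagents that add atoms: none
Why: Acid-catalysed condensation of the β-keto ester with the amino ester should give the hydrogen-bonded (Z)-enamino ester, which fixes the enamine geometry needed for the asymmetric alkylation.

Step 7
Reactants: 11; 12 1-bromo-3-methylbut-2-ene (prenyl bromide)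
Product: 15 methyl (2S,4S)-2-acetyl-7-methyl-2-(3-methylbut-2-en-1-yl)-4-(2-methylprop-1-en-1-yl)oct-7-enoate, via N-lithio enamine 13 (not isolated), via alkylated imine 14 (not isolated)
Conditions: LiN(i-Pr)2 (1.1 equiv), toluene, −78 °C; HMPA (1 equiv); 12, −78 → −40 °C; then 1 M HCl, THF, 0 °C
Reagents that add atoms: water, O
Why: Chiral enamine (aza-enolate) alkylation: in the N-lithio enamino ester lithium is chelated by nitrogen and the valine ester carbonyl, the isopropyl group shields one face of the future C6 and prenyl bromide should enter from the other, setting 2S (C6 of the target) as a non-epimerisable quaternary centre before mild imine hydrolysis releases the ketone.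

Step 8
Reactants: 16 (4S)-4-benzyl-3-propanoyl-1,3-oxazolidin-2-one; 17 acetaldehyde
Product: 20 (4S)-4-benzyl-3-[(2S,3R)-3-hydroxy-2-methylbutanoyl]-1,3-oxazolidin-2-one, via boron enolate 18 (not isolated), via boron aldolate 19 (not isolated)
Conditions: Bu2BOTf, i-Pr2NEt, CH2Cl2, 0 °C; 17, −78 → 0 °C; then pH 7 buffer, MeOH, 30% H2O2, 0 °C
Reagents that add atoms: none
Why: Evans syn aldol reaction: the (Z)-boron enolate should react through a chair Zimmerman–Traxler transition state on the face opposite the benzyl group, giving the (2S,3R) syn adduct whose two centres become C3 and C2 of ring B.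

Step 9
Reactants: 20
Product: 21 (2S,3R)-3-hydroxy-N-methoxy-N,2-dimethylbutanamide
Conditions: MeNH(OMe)·HCl, AlMe3, CH2Cl2, −10 → 23 °C; 0.5 M HCl work-up
Reagents that add atoms: N,O-dimethylhydroxylamine hydrochloride, CNOC.Cl
Why: Aluminium amide transamination of the N-acyl oxazolidinone (Weinreb amide formation), assisted by the free β-hydroxyl, should cleave the auxiliary without epimerising the α-centre.

Step 10
Reactants: 21
Product: 23 (4S,5R)-1-ethoxy-5-hydroxy-4-methylhex-1-yn-3-one, via lithium hemiaminal 22 (not isolated)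
Conditions: ethoxyacetylene, n-BuLi, THF, −78 °C (3 equiv of acetylide); then 21, −78 → −20 °C; AcOH quench at −78 °C
Reagents that add atoms: ethoxyacetylene, C#COCC
Why: Weinreb ketone synthesis: the alkynyllithium adds once and the chelated tetrahedral intermediate should survive until the cold acidic quench, so over-addition and retro-aldol cleavage are avoided.

Step 11
Reactants: 23
Product: 24 (2R,3S)-6-ethoxy-2,3-dimethyl-2,3-dihydro-4H-pyran-4-one
Conditions: AuCl(PPh3) (2 mol %), AgOTf (2 mol %), CH2Cl2, 23 °C
Reagents that add atoms: none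
Why: π-Acid-catalysed 6-endo-dig oxa-cyclisation (hydroalkoxylation) of the β-hydroxy ynone: the push–pull alkyne should be attacked by the hydroxyl at the ethoxy-bearing carbon, closing ring B (O1–C8a) under neutral conditions with the cis C2/C3 centres untouched.

Step 12
Reactants: 15; 24
Product: 27 (2R,3S,6S)-4-hydroxy-2,3-dimethyl-6-(3-methylbut-2-en-1-yl)-6-[(2S)-5-methyl-2-(2-methylprop-1-en-1-yl)hex-5-en-1-yl]-2,3-dihydro-5H-chromene-5,7(6H)-dione, via lithium enolate 25 (not isolated), via vinylogous ester 26 (not isolated)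
Conditions: LiN(SiMe3)2 (1.1 equiv), THF, −78 °C; then 24, −78 → 23 °C (45 °C if needed); 1 M HCl to pH 3
Reagents that add atoms: none
Why: The kinetic lithium enolate 25 (C8 is the only enolisable position of the C7 ketone because C6 is quaternary) should add to C8a of the vinylogous carbonate 24 and expel ethoxide (conjugate addition–elimination; 1,2-addition to the deactivated C4 carbonyl is a reversible aldol), after which the released ethoxide deprotonates the doubly activated C8–H of 26 and the extended enolate attacks the C5 methyl ester through C4a with loss of methoxide. The closest known reaction type is the Michael–Dieckmann (Staunton–Weinreb) annulation of an ester-bearing carbanion onto a β-alkoxy-α,β-unsaturated carbonyl compound. The first bond (C8–C8a) is intermolecular, and ring A is then closed by a 6-(enolexo)-exo-trig Dieckmann condensation (C4a onto C5) that is made irreversible by immediate deprotonation of the β-triketone product. No stereocentre is created: C6, the side-chain centre and C2/C3 are carried through, C6 being non-epimerisable. The step needs regiocontrol, secured because only C4a can reach the ester in a six-membered transition state and the quaternary C6 cannot act as a competing nucleophile, and it needs retention of the cis C2/C3 relationship, secured by using only 1.1 equiv of amide base and by the fact that every intermediate after the first C–C bond is a stabilised enolate that resists deprotonation at C3.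

Step 13
Reactants: 27; 28 3-phenylprop-2-ynal
Product: 29 enol δ-lactone of 30 between the C7 enol oxygen and the carboxyl group, i.e. a (4S)-4-phenyl-3,4-dihydro-2H-pyran-2-one ring (ring C) fused at C7–O/C8 of the (2R,3S,6S)-2,3-dimethyl-6-(3-methylbut-2-en-1-yl)-6-[(2S)-5-methyl-2-(2-methylprop-1-en-1-yl)hex-5-en-1-yl]-2,3-dihydro-4H-chromene-4,5(6H)-dione core
Conditions: aminoindanol-derived N-mesityl triazolium chloride (single enantiomer, 10 mol %), toluene, 40 °C, no added base
Reagents that add atoms: none
Why: Carbene-catalysed redox annulation of the Coates–Claisen type: the ynal is converted into an α,β-unsaturated acyl azolium, the C7 enol should add through C8 (the only free nucleophilic carbon) and O7 then closes the lactone, with the chiral triazolium fixing the face of the β-carbon so that the benzylic centre is S.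

Step 14
Reactants: 29
Product: 30 (3S)-3-[(2R,3S,6S)-4-hydroxy-2,3-dimethyl-6-(3-methylbut-2-en-1-yl)-6-[(2S)-5-methyl-2-(2-methylprop-1-en-1-yl)hex-5-en-1-yl]-5,7-dioxo-3,5,6,7-tetrahydro-2H-chromen-8-yl]-3-phenylpropanoic acid (CNP0155375.1)
Conditions: LiOH (2.2 equiv), THF/H2O (3:1), 0 °C; then 1 M HCl to pH 3 at 0 °C
Reagents that add atoms: lithium hydroxide, [Li+].[OH-]
Why: Saponification of the activated enol ester should open the temporary ring C to the C7 carbonyl and the free acid, while the β-triketone is present as its enolate, which protects C3 from epimerisation and the C5–C6 bond from retro-Claisen cleavage at 0 °C.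

**Compound list**

1 | (E)-1,4-dibromobut-2-ene | BrC/C=C/CBr | starting material
2 | 2-(2-bromoethyl)-2-methyl-1,3-dioxolane | CC1(CCBr)OCCO1 | starting material
3 | [2-(2-methyl-1,3-dioxolan-2-yl)ethyl]magnesium bromide | CC1(CC[Mg]Br)OCCO1 | intermediate
4 | 2-[(3R)-3-(bromomethyl)pent-4-en-1-yl]-2-methyl-1,3-dioxolane | CC1(CC[C@H](C=C)CBr)OCCO1 | intermediate
5 | 2-[(3R)-3-(bromomethyl)-5-methylhex-4-en-1-yl]-2-methyl-1,3-dioxolane | CC1(CC[C@H](C=C(C)C)CBr)OCCO1 | intermediate
6 | (5R)-5-(bromomethyl)-7-methyloct-6-en-2-one | CC(=O)CC[C@H](C=C(C)C)CBr | intermediate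
7 | (5R)-5-(bromomethyl)-2,7-dimethylocta-1,6-diene | C=C(C)CC[C@H](C=C(C)C)CBr | intermediate
8 | methyl 3-oxobutanoate | CC(=O)CC(=O)OC | starting material
9 | methyl (4S)-2-acetyl-7-methyl-4-(2-methylprop-1-en-1-yl)oct-7-enoate (both C2 epimers) | C=C(C)CC[C@H](C=C(C)C)CC(C(C)=O)C(=O)OC | intermediate
10 | L-valine tert-butyl ester hydrochloride | CC(C)[C@H](N)C(=O)OC(C)(C)C.Cl | starting material
11 | methyl (2Z,4S)-2-[1-{[(2S)-1-(tert-butoxy)-3-methyl-1-oxobutan-2-yl]amino}ethylidene]-7-methyl-4-(2-methylprop-1-en-1-yl)oct-7-enoate | C=C(C)CC[C@H](C=C(C)C)C/C(C(=O)OC)=C(\C)N[C@@H](C(C)C)C(=O)OC(C)(C)C | intermediate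
12 | 1-bromo-3-methylbut-2-ene | CC(C)=CCBr | starting material
13 | N-lithio derivative of enamino ester 11 | C=C(C)CC[C@H](C=C(C)C)C/C(C(=O)OC)=C(\C)N([Li])[C@@H](C(C)C)C(=O)OC(C)(C)C | intermediate
14 | methyl (2S,4S)-2-[1-{[(2S)-1-(tert-butoxy)-3-methyl-1-oxobutan-2-yl]imino}ethyl]-7-methyl-2-(3-methylbut-2-en-1-yl)-4-(2-methylprop-1-en-1-yl)oct-7-enoate | C=C(C)CC[C@H](C=C(C)C)C[C@@](C(C)=N[C@@H](C(C)C)C(=O)OC(C)(C)C)(CC=C(C)C)C(=O)OC | intermediate
15 | methyl (2S,4S)-2-acetyl-7-methyl-2-(3-methylbut-2-en-1-yl)-4-(2-methylprop-1-en-1-yl)oct-7-enoate | C=C(C)CC[C@H](C=C(C)C)C[C@@](C(C)=O)(CC=C(C)C)C(=O)OC | intermediate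
16 | (4S)-4-benzyl-3-propanoyl-1,3-oxazolidin-2-one | CCC(=O)N1[C@@H](Cc2ccccc2)COC1=O | starting material
17 | acetaldehyde | CC=O | starting material
18 | (Z)-dibutylboron enolate of 16 | C/C=C(\OB(CCCC)CCCC)N1[C@@H](Cc2ccccc2)COC1=O | intermediate
19 | dibutylboron aldolate of 20 | O=C(N1[C@@H](Cc2ccccc2)COC1=O)[C@@H](C)[C@@H](C)OB(CCCC)CCCC | intermediate
20 | (4S)-4-benzyl-3-[(2S,3R)-3-hydroxy-2-methylbutanoyl]-1,3-oxazolidin-2-one | O=C(N1[C@@H](Cc2ccccc2)COC1=O)[C@@H](C)[C@@H](C)O | intermediate
21 | (2S,3R)-3-hydroxy-N-methoxy-N,2-dimethylbutanamide | CON(C)C(=O)[C@@H](C)[C@@H](C)O | intermediate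
22 | dilithium salt of the tetrahedral adduct of 21 and ethoxyacetylide | CCOC#CC(O[Li])(N(C)OC)[C@@H](C)[C@@H](C)O[Li] | intermediate
23 | (4S,5R)-1-ethoxy-5-hydroxy-4-methylhex-1-yn-3-one | CCOC#CC(=O)[C@@H](C)[C@@H](C)O | intermediate
24 | (2R,3S)-6-ethoxy-2,3-dimethyl-2,3-dihydro-4H-pyran-4-one | CCOC1=CC(=O)[C@@H](C)[C@@H](C)O1 | intermediate
25 | lithium enolate of 15 (at the acetyl methyl) | C=C(C)CC[C@H](C=C(C)C)C[C@@](C(=C)O[Li])(CC=C(C)C)C(=O)OC | intermediate
26 | methyl (2S,4S)-2-{2-[(2R,3S)-2,3-dimethyl-4-oxo-3,4-dihydro-2H-pyran-6-yl]acetyl}-7-methyl-2-(3-methylbut-2-en-1-yl)-4-(2-methylprop-1-en-1-yl)oct-7-enoate (present as its lithium dienolate) | C=C(C)CC[C@H](C=C(C)C)C[C@@](C(=O)CC1=CC(=O)[C@@H](C)[C@@H](C)O1)(CC=C(C)C)C(=O)OC | intermediate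
27 | (2R,3S,6S)-4-hydroxy-2,3-dimethyl-6-(3-methylbut-2-en-1-yl)-6-[(2S)-5-methyl-2-(2-methylprop-1-en-1-yl)hex-5-en-1-yl]-2,3-dihydro-5H-chromene-5,7(6H)-dione | C=C(C)CC[C@H](C=C(C)C)C[C@@]1(CC=C(C)C)C(=O)C2=C(O)[C@@H](C)[C@@H](C)OC2=CC1=O | intermediate
28 | 3-phenylprop-2-ynal | O=CC#Cc1ccccc1 | starting material
29 | enol δ-lactone of 30 (ring C: (4S)-4-phenyl-3,4-dihydro-2H-pyran-2-one fused at C7–O/C8) | C=C(C)CC[C@H](C=C(C)C)C[C@@]1(CC=C(C)C)C(=O)C=2C(=O)[C@@H](C)[C@@H](C)OC=2C3=C1OC(=O)C[C@H]3c1ccccc1 | intermediate
30 | (3S)-3-[(2R,3S,6S)-4-hydroxy-2,3-dimethyl-6-(3-methylbut-2-en-1-yl)-6-[(2S)-5-methyl-2-(2-methylprop-1-en-1-yl)hex-5-en-1-yl]-5,7-dioxo-3,5,6,7-tetrahydro-2H-chromen-8-yl]-3-phenylpropanoic acid | C=C(C)CC[C@H](C=C(C)C)C[C@@]1(CC=C(C)C)C(=O)C2=C(O)[C@@H](C)[C@@H](C)OC2=C([C@@H](CC(=O)O)c2ccccc2)C1=O | target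

**Step count and risks**

Total step count: 14. Longest linear sequence: 10 (steps 1–7, then 12–14).

Steps most likely to fail:

1. Step 12 (key annulation). The conjugate addition to the electron-rich vinylogous carbonate may be slow, so that proton transfer, reversible 1,2-addition or base-induced epimerisation at C3 competes, or the sequence may stall before the Dieckmann closure onto the hindered ester. Fallback (stepwise, Lewis acid then base): starting from 15, soft enolisation (TMSOTf, Et3N, CH2Cl2, 0 °C) gives the silyl enol ether methyl (2S,4S)-7-methyl-2-(3-methylbut-2-en-1-yl)-4-(2-methylprop-1-en-1-yl)-2-{1-[(trimethylsilyl)oxy]ethenyl}oct-7-enoate F1. A Mukaiyama-type addition of F1 to 24 activated by TMSOTf (CH2Cl2, −78 °C), with loss of the ethoxy group as its silyl ether, gives 26 as an isolated compound. Treatment of 26 with KOt-Bu (1.05 equiv, THF, 0 → 23 °C) then effects the Dieckmann closure, and the route is rejoined at 27.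

2. Step 7 (quaternary centre). Facial selectivity of the aza-enolate alkylation may be insufficient, or alkylation of the hindered tetrasubstituted enamine may be slow. Fallback (no asymmetric induction, separation instead): starting from 9, direct prenylation (K2CO3, 12, acetone, reflux) gives 15 together with its C2 epimer methyl (2R,4S)-2-acetyl-7-methyl-2-(3-methylbut-2-en-1-yl)-4-(2-methylprop-1-en-1-yl)oct-7-enoate F2. Because C4 is fixed the two are diastereomers and would be separated by preparative HPLC, and the route is rejoined at 15.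

3. Step 13 (benzylic centre). Facial selectivity at the β-carbon may be poor in the presence of the existing centres, or the hindered and strongly acidic enol may react slowly with the acyl azolium. Fallback (conjugate arylation instead of carbene catalysis): starting from 27, C-selective Michael addition of the enol to ethyl propiolate followed by lactonisation (cat. DMAP, then AcOH, heat) gives the ring-A-fused 2H-pyran-2-one F3. A Hayashi–Miyaura asymmetric 1,4-addition of PhB(OH)2 to F3 (Rh(acac)(C2H4)2, 3 mol %, one antipode of Segphos, dioxane/H2O, 60 °C) then installs the phenyl group, and the route is rejoined at 29.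

**Further compounds**

F1 | step 12 | methyl (2S,4S)-7-methyl-2-(3-methylbut-2-en-1-yl)-4-(2-methylprop-1-en-1-yl)-2-{1-[(trimethylsilyl)oxy]ethenyl}oct-7-enoate | C=C(C)CC[C@H](C=C(C)C)C[C@@](C(=C)O[Si](C)(C)C)(CC=C(C)C)C(=O)OC
F2 | step 7 | methyl (2R,4S)-2-acetyl-7-methyl-2-(3-methylbut-2-en-1-yl)-4-(2-methylprop-1-en-1-yl)oct-7-enoate | C=C(C)CC[C@H](C=C(C)C)C[C@](C(C)=O)(CC=C(C)C)C(=O)OC
F3 | step 13 | 2H-pyran-2-one fused at C7–O/C8 of the (2R,3S,6S)-2,3-dimethyl-6-(3-methylbut-2-en-1-yl)-6-[(2S)-5-methyl-2-(2-methylprop-1-en-1-yl)hex-5-en-1-yl]-2,3-dihydro-4H-chromene-4,5(6H)-dione core | C=C(C)CC[C@H](C=C(C)C)C[C@@]1(CC=C(C)C)C(=O)C=2C(=O)[C@@H](C)[C@@H](C)OC=2C3=C1OC(=O)C=C3
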